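**Assumption:** drimane numbering is used (C1–C10 decalin, C11 the carbon bonded to the arene, C12 the methyl on C8; β = the face carrying the C10 methyl; primes for the arene). The sulfates are handled as salts but listed as free acids, as in the target SMILES.

## Retrosynthetic overview
1. The two sulfates go on last, onto a 2',5'-hydroquinone whose 4'-OH is held as a PMB ether. The 3'-CHO comes from directed lithiation between the 2'-O and 4'-O groups.
2. C8 (H α, Me β) comes from α-face reduction of an 8(12)-methylene made from a C8 ketone. The C9=C11 styrene comes from a Heck reaction of an aryl iodide with a 9-methylene-8-ketone.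
3. Ring B comes from an α-ketol ring expansion of a 1-acetyl-1-hydroxy-trans-hydrindane, in which C10 shifts from C8 to C9.
4. Ring A and the cyclopentane form together by enantioselective proton-initiated cyclisation of an (E)-dienyne. The cyclopentane is then enlarged to ring B.
5. The dienyne comes from homoprenyl bromide, acetylide, Me3Al and 5-bromopent-2-yne. The arene comes from hydroquinone.

## Route

Step 1
Reactants: 1 5-bromo-2-methylpent-2-ene
Product: 2 6-methylhept-5-en-1-yne
Conditions: LiC≡CH·H2NCH2CH2NH2, DMSO, 0 to 23 °C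
Reagents that add atoms: lithium acetylide [Li]C#C
Why: SN2 alkylation of an acetylide by an unhindered primary bromide, with no stereocentre involved.

Step 2
Reactants: 2 6-methylhept-5-en-1-yne
Product: 4 (1E)-1-iodo-2,6-dimethylhepta-1,5-diene, via alkenylalane 3 (not isolated)
Conditions: Me3Al, Cp2ZrCl2 (25 mol %), CH2Cl2, 0 to 23 °C; then I2, THF, −30 °C
Reagents that add atoms: trimethylaluminium C[Al](C)C; iodine II
Why: Negishi zirconium-catalysed syn-carboalumination places Me on the inner and Al on the terminal alkyne carbon, and iodinolysis with retention fixes the E alkene (the future C5=C10).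

Step 3
Reactants: 4 (1E)-1-iodo-2,6-dimethylhepta-1,5-diene, 5 5-bromopent-2-yne
Product: 7 (6E)-2,6-dimethyldodeca-2,6-dien-10-yne, via pent-3-ynylzinc bromide 6 (not isolated)
Conditions: 5, Zn dust, I2 (5 mol %), DMA, 80 °C; then 4, Pd(PPh3)4 (3 mol %), THF, 23 °C
Reagents that add atoms: none
Why: Negishi sp2–sp3 cross-coupling of an alkylzinc halide with an alkenyl iodide proceeds with retention of the alkene geometry.

Step 4
Reactants: 7 (6E)-2,6-dimethyldodeca-2,6-dien-10-yne
Product: 8 1-[(1S,3aS,7aS)-4,4,7a-trimethyloctahydro-1H-inden-1-yl]ethan-1-one (trans-hydrindane, 5α-H, 10β-Me, acetyl β on C8)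
Conditions: (S,S)-HN[P(=NSO2CF3)(O2C20H10Ar2)]2 (Ar = 3,5-(CF3)2C6H3; chiral imidodiphosphorimidate acid, 5 mol %), H2O (3 equiv), (CF3)3COH, −20 °C
Reagents that add atoms: water O
Why: Proposed new method: the confined chiral Brønsted acid protonates the terminal trisubstituted alkene of the chair-folded dienyne, anti addition across the E alkene closes ring A and sets 5α-H and 10β-Me, 5-exo attack of the methyl-substituted alkyne closes the cyclopentane, and the linear vinyl cation is trapped by water to give the enol and then the methyl ketone; the closest known reactions are the racemic acid-promoted alkyne-terminated polyene cyclisation and the imidodiphosphorimidate-catalysed enantioselective cyclisation of polyenols.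

Step 5
Reactants: 8 acetyl-trans-hydrindane
Product: 10 1-[(1R,3aS,7aS)-1-hydroxy-4,4,7a-trimethyloctahydro-1H-inden-1-yl]ethan-1-one (8α-OH, acetyl β), via hydroperoxide 9 (not isolated)
Conditions: KOt-Bu, O2 (1 atm), P(OEt)3, DMF–t-BuOH, −25 °C
Reagents that add atoms: dioxygen O=O
Why: Enolate autoxidation, as in the 17-hydroxylation of 20-keto steroids, takes the fully substituted enolate and O2 from the α face opposite the angular methyl, and the phosphite reduces the hydroperoxide in situ.

Step 6 (key step)
Reactants: 10 1-acetyl-1-hydroxy-trans-hydrindane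
Product: 11 (1R,4aS,8aS)-1-hydroxy-1,5,5,8a-tetramethyloctahydronaphthalen-2(1H)-one (9β-hydroxy-12-nordriman-8-one)
Conditions: KOH (30 mol %), MeOH, reflux
Reagents that add atoms: none
Why: α-Ketol (acyloin) ring expansion of the D-homoannulation type, in which the alkoxide drives a 1,2-shift of quaternary C10 from C8 to the acetyl carbon C9 with retention at C10, released trans-hydrindane strain makes it downhill, and the new C9 carbinol centre is erased in step 7.

Step 7
Reactants: 11 9β-hydroxy-12-nordriman-8-one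
Product: 12 (4aS,8aS)-5,5,8a-trimethyl-1-methylideneoctahydronaphthalen-2(1H)-one (12-nordrim-9(11)-en-8-one)
Conditions: SOCl2, pyridine, 0 °C
Reagents that add atoms: none
Why: E2 dehydration through the chlorosulfite is regiospecific because the only β-hydrogens are those of the C11 methyl (C10 is quaternary and C8 is a carbonyl).

Step 8
Reactants: 13 hydroquinone
Product: 14 1,4-bis(methoxymethoxy)benzene
Conditions: MOMCl, i-Pr2NEt, CH2Cl2, 0 to 23 °C
Reagents that add atoms: chloromethyl methyl ether COCCl
Why: Double O-alkylation installs protecting groups that also direct lithiation.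

Step 9
Reactants: 14 1,4-bis(methoxymethoxy)benzene
Product: 17 2,5-bis(methoxymethoxy)phenol, via aryllithium 15 (not isolated), via arylboronate 16 (not isolated)
Conditions: n-BuLi, THF, 0 °C; B(OMe)3, −78 to 23 °C; H2O2, aq NaOH, 0 °C
Reagents that add atoms: hydrogen peroxide OO
Why: Directed ortho-metalation (all four C–H positions are equivalent), borylation and peroxide oxidation of the arylboronate introduce the 4'-oxygen.

Step 10
Reactants: 17 2,5-bis(methoxymethoxy)phenol
Product: 18 2-[(4-methoxybenzyl)oxy]-1,4-bis(methoxymethoxy)benzene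
Conditions: PMBCl, K2CO3, DMF, 50 °C
Reagents that add atoms: 4-methoxybenzyl chloride COc1ccc(CCl)cc1
Why: Williamson etherification marks the 4'-oxygen with a group that is cleaved oxidatively and so stays apart from the two MOM ethers.

Step 11
Reactants: 18 PMB/bis-MOM arene
Product: 19 1-iodo-4-[(4-methoxybenzyl)oxy]-2,5-bis(methoxymethoxy)benzene
Conditions: NIS, CF3CO2H (5 mol %), MeCN, 0 to 23 °C
Reagents that add atoms: N-iodosuccinimide O=C1CCC(=O)N1I
Why: Electrophilic aromatic iodination goes to C1', the only position that is para to one oxygen (OPMB) and ortho to another (OMOM) without being flanked by two substituents.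

Step 12
Reactants: 12 12-nordrim-9(11)-en-8-one, 19 aryl iodide
Product: 20 (1Z,4aS,8aS)-1-{4-[(4-methoxybenzyl)oxy]-2,5-bis(methoxymethoxy)benzylidene}-5,5,8a-trimethyloctahydronaphthalen-2(1H)-one (aryl cis to C8, trans to C10)
Conditions: Pd(OAc)2 (5 mol %), P(o-tolyl)3, Et3N, DMF, 90 °C
Reagents that add atoms: none
Why: Mizoroki–Heck arylation adds the aryl group to the CH2 terminus, syn β-hydride elimination can only use a C11 hydrogen, and the lower-energy rotamer turns the aryl away from quaternary C10, which sets the alkene geometry of the target.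

Step 13
Reactants: 20 arylidene ketone
Product: 21 11-aryldrima-8(12),9(11)-diene (C8=CH2; aryl and geometry as in 20)
Conditions: Ph3PCH3Br, KOt-Bu, THF, 0 to 50 °C
Reagents that add atoms: methyltriphenylphosphonium bromide C[P+](c1ccccc1)(c1ccccc1)c1ccccc1.[Br-]
Why: Wittig methylenation of the C8 ketone brings in C12.

Step 14
Reactants: 21 cross-conjugated diene
Product: 22 (8S)-11-aryldrim-9(11)-ene (8α-H, 8β-CH3; aryl = 4-PMBO-2,5-(MOMO)2C6H2)
Conditions: 2-O2NC6H4SO2NHNH2, Et3N, CH2Cl2, 23 °C
Reagents that add atoms: none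
Why: Diimide reduction takes the unhindered 1,1-disubstituted alkene, leaves the hindered trisubstituted styrene untouched, and delivers both hydrogens syn from the α face opposite the axial C10 methyl, which sets C8 as S.

Step 15
Reactants: 22 (8S)-11-aryldrim-9(11)-ene
Product: 24 the 3'-carbaldehyde of 22, via aryllithium 23 (not isolated)
Conditions: n-BuLi, TMEDA, THF, −20 to 0 °C; DMF; then H2O
Reagents that add atoms: N,N-dimethylformamide CN(C)C=O
Why: Directed ortho-metalation takes the most acidic position, C3' between the OMOM and OPMB groups, and DMF formylates it.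

Step 16
Reactants: 24 aldehyde
Product: 25 the 2',5'-dihydroxy-4'-OPMB-3'-carbaldehyde
Conditions: HCl (cat.), MeOH–THF, 23 °C, short contact time
Reagents that add atoms: none
Why: Acid-catalysed acetal exchange removes both MOM ethers while the aryl PMB ether survives.

Step 17
Reactants: 25 hydroquinone
Product: 26 the 2',5'-bis(hydrogen sulfate) 4'-PMB ether (handled as the bis(tetrabutylammonium) salt)
Conditions: SO3·pyridine (6 equiv), pyridine, 40 °C; then n-Bu4NHSO4 extraction
Reagents that add atoms: sulfur trioxide–pyridine O=S(=O)([O-])[n+]1ccccc1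
Why: O-Sulfation reaches only the two free phenols because the 4'-oxygen is blocked.

Step 18
Reactants: 26 bis-sulfate PMB ether
Product: 27 target CNP0309628.1
Conditions: DDQ, CH2Cl2–pH 7 buffer, 0 to 23 °C; then cation exchange (H+ form)
Reagents that add atoms: none
Why: Oxidative PMB cleavage under neutral conditions frees the 4'-OH without touching the aryl sulfates, the aldehyde or the now electron-poor styrene.

## Compound list
1 | 5-bromo-2-methylpent-2-ene | CC(C)=CCCBr | starting material
2 | 6-methylhept-5-en-1-yne | CC(C)=CCCC#C | intermediate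
3 | (E)-(2,6-dimethylhepta-1,5-dienyl)dimethylalane | CC(C)=CCC/C(C)=C/[Al](C)C | intermediate
4 | (1E)-1-iodo-2,6-dimethylhepta-1,5-diene | CC(C)=CCC/C(C)=C/I | intermediate
5 | 5-bromopent-2-yne | CC#CCCBr | starting material
6 | pent-3-ynylzinc bromide | CC#CCC[Zn]Br | intermediate
7 | (6E)-2,6-dimethyldodeca-2,6-dien-10-yne | CC#CCC/C=C(\C)CCC=C(C)C | intermediate
8 | 1-[(1S,3aS,7aS)-4,4,7a-trimethyloctahydro-1H-inden-1-yl]ethanone | CC(=O)[C@H]1CC[C@H]2C(C)(C)CCC[C@]12C | intermediate
9 | 8α-hydroperoxide of 8 | CC(=O)[C@@]1(OO)CC[C@H]2C(C)(C)CCC[C@]12C | intermediate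
10 | 1-[(1R,3aS,7aS)-1-hydroxy-4,4,7a-trimethyloctahydro-1H-inden-1-yl]ethanone | CC(=O)[C@@]1(O)CC[C@H]2C(C)(C)CCC[C@]12C | intermediate
11 | (1R,4aS,8aS)-1-hydroxy-1,5,5,8a-tetramethyloctahydronaphthalen-2(1H)-one | O=C1CC[C@H]2C(C)(C)CCC[C@]2(C)[C@@]1(C)O | intermediate
12 | (4aS,8aS)-5,5,8a-trimethyl-1-methylideneoctahydronaphthalen-2(1H)-one | O=C1CC[C@H]2C(C)(C)CCC[C@]2(C)C1=C | intermediate
13 | hydroquinone | Oc1ccc(O)cc1 | starting material
14 | 1,4-bis(methoxymethoxy)benzene | COCOc1ccc(OCOC)cc1 | intermediate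
15 | 2,5-bis(methoxymethoxy)phenyllithium | [Li]c1cc(OCOC)ccc1OCOC | intermediate
16 | dimethyl 2,5-bis(methoxymethoxy)phenylboronate | COB(OC)c1cc(OCOC)ccc1OCOC | intermediate
17 | 2,5-bis(methoxymethoxy)phenol | COCOc1ccc(OCOC)c(O)c1 | intermediate
18 | 2-[(4-methoxybenzyl)oxy]-1,4-bis(methoxymethoxy)benzene | COCOc1ccc(OCOC)c(OCc2ccc(OC)cc2)c1 | intermediate
19 | 1-iodo-4-[(4-methoxybenzyl)oxy]-2,5-bis(methoxymethoxy)benzene | COCOc1cc(OCc2ccc(OC)cc2)c(OCOC)cc1I | intermediate
20 | arylidene ketone (aryl cis to C8) | O=C1CC[C@H]2C(C)(C)CCC[C@]2(C)/C1=C/c1cc(OCOC)c(OCc3ccc(OC)cc3)cc1OCOC | intermediate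
21 | 11-aryldrima-8(12),9(11)-diene | C=C1CC[C@H]2C(C)(C)CCC[C@]2(C)/C1=C/c1cc(OCOC)c(OCc3ccc(OC)cc3)cc1OCOC | intermediate
22 | (8S)-11-aryldrim-9(11)-ene | C[C@H]1CC[C@H]2C(C)(C)CCC[C@]2(C)/C1=C/c1cc(OCOC)c(OCc3ccc(OC)cc3)cc1OCOC | intermediate
23 | 3'-lithio derivative of 22 | C[C@H]1CC[C@H]2C(C)(C)CCC[C@]2(C)/C1=C/c1cc(OCOC)c(OCc3ccc(OC)cc3)c([Li])c1OCOC | intermediate
24 | 3'-carbaldehyde | C[C@H]1CC[C@H]2C(C)(C)CCC[C@]2(C)/C1=C/c1cc(OCOC)c(OCc3ccc(OC)cc3)c(C=O)c1OCOC | intermediate
25 | 2',5'-dihydroxy-4'-OPMB aldehyde | C[C@H]1CC[C@H]2C(C)(C)CCC[C@]2(C)/C1=C/c1cc(O)c(OCc3ccc(OC)cc3)c(C=O)c1O | intermediate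
26 | 2',5'-bis(hydrogen sulfate) 4'-PMB ether | C[C@H]1CC[C@H]2C(C)(C)CCC[C@]2(C)/C1=C/c1cc(OS(=O)(=O)O)c(OCc3ccc(OC)cc3)c(C=O)c1OS(=O)(=O)O | intermediate
27 | CNP0309628.1 | C[C@H]1CC[C@H]2C(C)(C)CCC[C@]2(C)/C1=C/c1cc(OS(=O)(=O)O)c(O)c(C=O)c1OS(=O)(=O)O | target

## Step count
- **Total steps:** 18.
- **Longest linear sequence:** 14 (steps 1–7, then 12–18).

## Steps most likely to fail

**Step 4 (the proposed new step).** The acid may protonate unselectively, give low enantioselectivity, or stop after the first ring. The fallback sets out from 7 and comes back at 8. The known racemic alkyne-terminated cyclisation is run with CF3CO2H and ethylene carbonate in ClCH2CH2Cl at 0 °C, followed by K2CO3 in aqueous MeOH. It gives 8 together with the mirror-image ketone F1. The two are separated by preparative supercritical-fluid chromatography on a cellulose tris(3,5-dimethylphenylcarbamate) phase.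

**Step 12 (Heck reaction).** The 1,1-disubstituted enone next to a quaternary carbon may react sluggishly. The fallback sets out from 10 and 19 and comes back at 20. The arene is attached before ring enlargement by palladium-catalysed enolate arylation of the only enolisable position of 10, the acetyl methyl. Conditions are Pd2(dba)3, 2-dicyclohexylphosphino-2',4',6'-triisopropylbiphenyl and K3PO4 in toluene at 70 °C, giving the benzyl ketone ketol F2. KOH in MeOH then effects the same α-ketol ring expansion to the 9-hydroxy-9-arylmethyl ketone F3. SOCl2 in pyridine dehydrates F3 towards the benzylic hydrogens to give 20.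

**Step 14 (selective reduction).** Chemoselectivity and face selectivity on the twisted diene are uncertain. The fallback sets out from 20 and comes back at 22, so step 13 is skipped. MeLi with CeCl3 adds to the C8 ketone from the open α face and gives the 8β-hydroxy-8α-methyl allylic alcohol F4. n-BuLi and ClCO2Me convert it into the methyl carbonate F5. Tsuji formate hydrogenolysis follows (Pd2(dba)3, n-Bu3P, HCO2H–Et3N, THF). Ionisation anti to the β-carbonate puts palladium on the α face. Hydride is then delivered from palladium to the more substituted allyl terminus C8, which gives 8α-H and 8β-CH3 with the C9=C11 alkene retained.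

## Further compounds
F1 | step 4 | 1-[(1R,3aR,7aR)-4,4,7a-trimethyloctahydro-1H-inden-1-yl]ethanone (enantiomer of 8) | CC(=O)[C@@H]1CC[C@@H]2C(C)(C)CCC[C@@]12C
F2 | step 12 | 2-aryl-1-[(1R,3aS,7aS)-1-hydroxy-4,4,7a-trimethyloctahydro-1H-inden-1-yl]ethanone (aryl as in 19) | O=C(Cc1cc(OCOC)c(OCc3ccc(OC)cc3)cc1OCOC)[C@@]1(O)CC[C@H]2C(C)(C)CCC[C@]12C
F3 | step 12 | 9β-hydroxy-11-aryl-12-nordriman-8-one | O=C1CC[C@H]2C(C)(C)CCC[C@]2(C)[C@@]1(Cc1cc(OCOC)c(OCc3ccc(OC)cc3)cc1OCOC)O
F4 | step 14 | 8β-hydroxy-8α-methyl-11-aryldrim-9(11)-ene | C[C@]1(O)CC[C@H]2C(C)(C)CCC[C@]2(C)/C1=C/c1cc(OCOC)c(OCc3ccc(OC)cc3)cc1OCOC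
F5 | step 14 | methyl carbonate of F4 | C[C@]1(OC(=O)OC)CC[C@H]2C(C)(C)CCC[C@]2(C)/C1=C/c1cc(OCOC)c(OCc3ccc(OC)cc3)cc1OCOC
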